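**Retrosynthetic overview**
1. The pyridine ring is closed last: both C–N bonds of the isoquinoline (N–C1 and N–C3) come from ammonia and the o-allylaryl methyl ketone 15, by ketimine formation and an oxidative 6-exo amination (key step).
2. 15 comes from aryl chloride 14 by allyl–boron coupling; 14 comes from a bromine-selective Suzuki union of bromo-chloro ketone 12 with the naphthyl boronate made in the flask from triflate 7.
3. 12 comes from 1-bromo-4-chloro-2-fluorobenzene: lithiation between F and Cl, acetylation, then SNAr exchange of F for OMe.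
4. 7 comes from 2-bromoanisole: Fischer carbene, Dötz benzannulation with propyne, triflation in the same flask.
5. Ring order: second carbocycle of the naphthalene (step 2), biaryl bond (step 5), pyridine ring of the isoquinoline (step 7).

Assumption: the target SMILES has no stereodescriptor and no stereocentre, so the biaryl axis is taken as unspecified and is formed without control in step 5.

All reagents used (Cr(CO)6, Me3OBF4, propyne, Tf2O, N-methoxy-N-methylacetamide, B2pin2, allylB(pin), TiCl4, NH3) are catalogue items.

**Step 1**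
Reactants: 1 2-bromoanisole
Product: 4 pentacarbonyl[methoxy(2-methoxyphenyl)methylidene]chromium, via 2-methoxyphenyllithium 2 (not isolated), via lithium pentacarbonyl(2-methoxybenzoyl)chromate 3 (not isolated)
Conditions: n-BuLi, Et2O, −78 → 0 °C; Cr(CO)6, Et2O, 0 → 25 °C; then Me3OBF4, CH2Cl2/H2O, 0 °C
Reagents that add atoms: chromium hexacarbonyl Cr(CO)6, [Cr].[C-]#[O+].[C-]#[O+].[C-]#[O+].[C-]#[O+].[C-]#[O+].[C-]#[O+]; trimethyloxonium tetrafluoroborate, C[O+](C)C.F[B-](F)(F)F
Why: Fischer carbene synthesis: the aryllithium from Br/Li exchange adds to a CO ligand of Cr(CO)6 and the acyl chromate is O-methylated by the Meerwein salt.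

**Step 2**
Reactants: 4 pentacarbonyl[methoxy(2-methoxyphenyl)methylidene]chromium
Product: 7 4,5-dimethoxy-2-methylnaphthalen-1-yl trifluoromethanesulfonate, via tricarbonyl(η6-4,5-dimethoxy-2-methylnaphthalen-1-ol)chromium 5 (not isolated), via tricarbonyl(η6-4,5-dimethoxy-2-methylnaphthalen-1-yl trifluoromethanesulfonate)chromium 6 (not isolated)
Conditions: propyne (4 equiv), THF, 50 °C, sealed tube; concentrate; Tf2O, i-Pr2NEt, CH2Cl2, −78 → 0 °C; then air, hν, Et2O, 25 °C
Reagents that add atoms: propyne, CC#C; trifluoromethanesulfonic anhydride, O=S(=O)(OS(=O)(=O)C(F)(F)F)C(F)(F)F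
Why: Dötz benzannulation (alkyne insertion, CO insertion, electrocyclisation) builds the second naphthalene ring with the methyl of the terminal alkyne next to the new phenol and the two methoxy groups peri to each other; the air-sensitive naphthol is triflated while still bound to Cr(CO)3 and the metal is then removed by air and light.

**Step 3**
Reactants: 8 1-bromo-4-chloro-2-fluorobenzene
Product: 11 1-(3-bromo-6-chloro-2-fluorophenyl)ethan-1-one, via (3-bromo-6-chloro-2-fluorophenyl)lithium 9 (not isolated), via tetrahedral lithium adduct 10 (not isolated)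
Conditions: LiN(i-Pr)2, THF, −78 °C; MeC(O)N(OMe)Me, −78 → 0 °C; then 1 M HCl
Reagents that add atoms: N-methoxy-N-methylacetamide, CC(=O)N(C)OC
Why: Directed ortho-lithiation removes the most acidic proton, the one flanked by F and Cl, without halogen exchange at −78 °C, and Weinreb acylation stops at the ketone through the chelated tetrahedral adduct.

**Step 4**
Reactants: 11 1-(3-bromo-6-chloro-2-fluorophenyl)ethan-1-one
Product: 12 1-(3-bromo-6-chloro-2-methoxyphenyl)ethan-1-one
Conditions: NaOMe, MeOH, 50 °C
Reagents that add atoms: sodium methoxide, C[O-].[Na+]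
Why: Nucleophilic aromatic substitution (SNAr): the fluoride ortho to the acyl group is displaced by methoxide far faster than the chloride because addition is rate-limiting, and the C–Br bond is untouched.

**Step 5**
Reactants: 7 4,5-dimethoxy-2-methylnaphthalen-1-yl trifluoromethanesulfonate; 12 1-(3-bromo-6-chloro-2-methoxyphenyl)ethan-1-one
Product: 14 1-[6-chloro-3-(4,5-dimethoxy-2-methylnaphthalen-1-yl)-2-methoxyphenyl]ethan-1-one, via naphthyl pinacol boronate 13 (not isolated)
Conditions: B2pin2, PdCl2(dppf) (5 mol%), KOAc, 1,4-dioxane, 100 °C; then 12, aq. K3PO4, 90 °C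
Reagents that add atoms: none
Why: Miyaura borylation of the triflate followed by Suzuki–Miyaura coupling in the same flask; zerovalent palladium with dppf inserts into C–Br much faster than into C–Cl, so the chloride survives for step 6, and the biaryl axis forms without control.

**Step 6**
Reactants: 14 1-[6-chloro-3-(4,5-dimethoxy-2-methylnaphthalen-1-yl)-2-methoxyphenyl]ethan-1-one
Product: 15 1-[3-(4,5-dimethoxy-2-methylnaphthalen-1-yl)-2-methoxy-6-(prop-2-en-1-yl)phenyl]ethan-1-one
Conditions: allylB(pin), Pd(OAc)2 (3 mol%), SPhos (6 mol%), K3PO4, THF/H2O, 60 °C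
Reagents that add atoms: allylboronic acid pinacol ester, C=CCB1OC(C)(C)C(C)(C)O1
Why: Suzuki–Miyaura allylation of an aryl chloride activated by its ortho acyl group; the unsubstituted allyl group raises no regiochemical question and the mild temperature limits alkene migration.

**Step 7**
Reactants: 15 1-[3-(4,5-dimethoxy-2-methylnaphthalen-1-yl)-2-methoxy-6-(prop-2-en-1-yl)phenyl]ethan-1-one
Product: 18 7-(4,5-dimethoxy-2-methylnaphthalen-1-yl)-8-methoxy-1,3-dimethylisoquinoline, via N-H ketimine 16 (not isolated), via 3-methylidene-3,4-dihydroisoquinoline 17 (not isolated)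
Conditions: NH3 (excess), TiCl4 (0.6 equiv), toluene, −20 → 25 °C; filter under Ar, concentrate; then Pd(OAc)2 (10 mol%), pyridine (40 mol%), O2 (1 atm), toluene, 80 °C
Reagents that add atoms: ammonia, N
Why: Proposed new method: the N–H ketimine 16 made from the hindered ketone and ammonia is metalated at nitrogen by Pd(OAc)2 to a ketimido–palladium species (the intermediate that the Narasaka aza-Heck reaction reaches by N–O oxidative addition), which inserts the pendant alkene by 6-exo syn-aminopalladation; β-hydride elimination gives the exocyclic enamine 17, its tautomerisation to the aromatic isoquinoline is strongly downhill, and O2 returns zerovalent palladium to divalent palladium. The closest known reactions are the Narasaka–Heck cyclisation of o-allylaryl ketone O-acyl oximes and aerobic aza-Wacker cyclisations of sulfonamides; to my knowledge a free N–H ketimine from ammonia has not been used as the nitrogen partner. The product nitrogen is flanked by two methyl groups and should bind palladium weakly, and alkene migration to the 1-propenyl isomer is not fatal because its azatriene can close by 6π-electrocyclisation and be dehydrogenated to the same product.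

**Compound list** (no stereocentres; biaryl axis unspecified)
1 | 2-bromoanisole | COc1ccccc1Br | starting material
2 | 2-methoxyphenyllithium | [Li]c1ccccc1OC | intermediate
3 | lithium pentacarbonyl(2-methoxybenzoyl)chromate | [Li+].O=C([Cr-])c1ccccc1OC.[C-]#[O+].[C-]#[O+].[C-]#[O+].[C-]#[O+].[C-]#[O+] | intermediate
4 | pentacarbonyl[methoxy(2-methoxyphenyl)methylidene]chromium | COC(=[Cr])c1ccccc1OC.[C-]#[O+].[C-]#[O+].[C-]#[O+].[C-]#[O+].[C-]#[O+] | intermediate
5 | tricarbonyl(η6-4,5-dimethoxy-2-methylnaphthalen-1-ol)chromium (η6 bonding written as separate fragments) | COc1cc(C)c(O)c2cccc(OC)c12.[Cr].[C-]#[O+].[C-]#[O+].[C-]#[O+] | intermediate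
6 | tricarbonyl(η6-4,5-dimethoxy-2-methylnaphthalen-1-yl trifluoromethanesulfonate)chromium (η6 bonding written as separate fragments) | COc1cc(C)c(OS(=O)(=O)C(F)(F)F)c2cccc(OC)c12.[Cr].[C-]#[O+].[C-]#[O+].[C-]#[O+] | intermediate
7 | 4,5-dimethoxy-2-methylnaphthalen-1-yl trifluoromethanesulfonate | COc1cc(C)c(OS(=O)(=O)C(F)(F)F)c2cccc(OC)c12 | intermediate
8 | 1-bromo-4-chloro-2-fluorobenzene | Fc1cc(Cl)ccc1Br | starting material
9 | (3-bromo-6-chloro-2-fluorophenyl)lithium | [Li]c1c(F)c(Br)ccc1Cl | intermediate
10 | lithium 1-(3-bromo-6-chloro-2-fluorophenyl)-1-[methoxy(methyl)amino]ethan-1-olate | [Li+].CON(C)C(C)([O-])c1c(F)c(Br)ccc1Cl | intermediate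
11 | 1-(3-bromo-6-chloro-2-fluorophenyl)ethan-1-one | CC(=O)c1c(F)c(Br)ccc1Cl | intermediate
12 | 1-(3-bromo-6-chloro-2-methoxyphenyl)ethan-1-one | CC(=O)c1c(OC)c(Br)ccc1Cl | intermediate
13 | 2-(4,5-dimethoxy-2-methylnaphthalen-1-yl)-4,4,5,5-tetramethyl-1,3,2-dioxaborolane | COc1cc(C)c(B2OC(C)(C)C(C)(C)O2)c2cccc(OC)c12 | intermediate
14 | 1-[6-chloro-3-(4,5-dimethoxy-2-methylnaphthalen-1-yl)-2-methoxyphenyl]ethan-1-one | CC(=O)c1c(Cl)ccc(-c2c(C)cc(OC)c3c(OC)cccc23)c1OC | intermediate
15 | 1-[3-(4,5-dimethoxy-2-methylnaphthalen-1-yl)-2-methoxy-6-(prop-2-en-1-yl)phenyl]ethan-1-one | C=CCc1ccc(-c2c(C)cc(OC)c3c(OC)cccc23)c(OC)c1C(C)=O | intermediate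
16 | 1-[3-(4,5-dimethoxy-2-methylnaphthalen-1-yl)-2-methoxy-6-(prop-2-en-1-yl)phenyl]ethan-1-imine | C=CCc1ccc(-c2c(C)cc(OC)c3c(OC)cccc23)c(OC)c1C(C)=N | intermediate
17 | 7-(4,5-dimethoxy-2-methylnaphthalen-1-yl)-8-methoxy-1-methyl-3-methylidene-3,4-dihydroisoquinoline | COc1c(-c2c(C)cc(OC)c3c(OC)cccc23)ccc2c1C(C)=NC(=C)C2 | intermediate
18 | 7-(4,5-dimethoxy-2-methylnaphthalen-1-yl)-8-methoxy-1,3-dimethylisoquinoline | COc1c(-c2c(C)cc(OC)c3c(OC)cccc23)ccc2cc(C)nc(C)c12 | target

**Totals**
Total step count: 7. Longest linear sequence: 5 (steps 1, 2, 5, 6, 7, or equally steps 3, 4, 5, 6, 7).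

**Steps most likely to fail**

Step 7 (the proposed new step). The risks are incomplete ketimine formation at the di-ortho-substituted ketone and poisoning or diversion of the palladium catalyst. The fallback uses known chemistry, sets out from 15 and comes back at 18. The allyl group is oxidised under Tsuji–Wacker conditions (PdCl2, CuCl, O2, DMF/H2O, 25 °C) to the 1,5-diketone 1-[2-acetyl-4-(4,5-dimethoxy-2-methylnaphthalen-1-yl)-3-methoxyphenyl]propan-2-one F3. This is then condensed with NH4OAc in AcOH at 80 °C, the classical 1,5-dicarbonyl-to-pyridine closure, to give 18.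

Step 5. The risks are slow borylation of the di-ortho-substituted, electron-rich triflate and protodeboronation of 13 during the hindered coupling. The fallback reverses the roles of the partners, sets out from 12 and 7 and comes back at 14. Bromine-selective Miyaura borylation of 12 (B2pin2, PdCl2(dppf), KOAc, dioxane, 80 °C) gives the less hindered boronate 1-[6-chloro-2-methoxy-3-(4,4,5,5-tetramethyl-1,3,2-dioxaborolan-2-yl)phenyl]ethan-1-one F2. F2 is coupled with triflate 7 under Pd(PPh3)4, K3PO4, KBr, dioxane, 100 °C, conditions under which the aryl chloride does not react.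

Step 2. The risks are the benzannulation with a gaseous alkyne and triflation of the phenol while it is still bound to chromium. The fallback separates ring construction from activation, sets out from 4 and comes back at 7. The benzannulation is run alone (propyne, THF, 50 °C) and the metal is stripped by stirring in air. The metal-free 4,5-dimethoxy-2-methylnaphthalen-1-ol F1 is isolated under argon and triflated in a separate flask (Tf2O, pyridine, CH2Cl2, 0 °C).

**Further compounds**
F1 | step 2 | 4,5-dimethoxy-2-methylnaphthalen-1-ol | COc1cc(C)c(O)c2cccc(OC)c12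
F2 | step 5 | 1-[6-chloro-2-methoxy-3-(4,4,5,5-tetramethyl-1,3,2-dioxaborolan-2-yl)phenyl]ethan-1-one | CC(=O)c1c(OC)c(B2OC(C)(C)C(C)(C)O2)ccc1Cl
F3 | step 7 | 1-[2-acetyl-4-(4,5-dimethoxy-2-methylnaphthalen-1-yl)-3-methoxyphenyl]propan-2-one | CC(=O)Cc1ccc(-c2c(C)cc(OC)c3c(OC)cccc23)c(OC)c1C(C)=O
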